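## Retrosynthetic overview

1. Target 17 ⇐ tertiary quinol 16 (O-methylation at C5) ⇐ phenol 15 (reagent-controlled ortho-hydroxylative dearomatisation at C5) ⇐ silyl ether 14 (desilylation).
2. 14 ⇐ ortho-quinone methide 11 + benzylic sulfonium ylide 12 by a [4+1] annulation that forms C2–C3 and O1–C2.
3. Feature used: C2 of the dihydrofuran ring is one benzylic carbon (it carries the trimethoxyphenyl group) bonded to both O1 and C3, and the methyl-bearing C3 sits on C3a next to the O1-bearing C7a. O1–C7a–C3a–C3 is therefore an oxa-diene and C2 a one-carbon partner.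
4. 11 ⇐ sulfone 7 ⇐ 2',4'-dihydroxyacetophenone 1 (bromination, Stille allylation, silylation, reduction, sulfinate exchange); 12 ⇐ salt 10 ⇐ benzyl chloride 8 + isothiocineole 9.
5. Ring order: both benzene rings are bought, the dihydrofuran ring is closed in step 7, and the carbocycle is dearomatised last.

Key step: step 7

Assumptions:
- Benzofuran numbering is used throughout: O1, C2 (aryl), C3 (methyl), C3a, C4, C5 (allyl), C6 (oxygen), C7, C7a. The target is (2S,3S,5R), with C2-aryl and C3-methyl trans.
- The sense of induction of isothiocineole is taken to parallel its benzylidene transfers to C=O and C=N, so the (1R,4R,5R) sulfide (from (R)-limonene) is written; if the first run gives the (2R,3R) series, the (1S,4S,5S) sulfide replaces it with no other change.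
- Salt 10 is expected as one diastereomer at sulfur (alkylation of the less hindered lone pair); the sulfur configuration of 10, 12 and 13 is left unwritten in the SMILES.
- The enantiomer of the chiral iodane in step 9 that favours 5R is found by trial; the reagent is drawn without its configuration.
- A triisopropylsilyl ether is used on the C6 oxygen because it must survive borohydride in methanol, sulfinic acid and carbonate.

## Route

Step 1
Reactants: 1 2',4'-dihydroxyacetophenone
Product: 2 1-(5-bromo-2,4-dihydroxyphenyl)ethanone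
Conditions: NBS (1.0 equiv), MeCN, 0 °C → rt
Reagents that add atoms: N-bromosuccinimide, O=C1CCC(=O)N1Br
Why: Electrophilic aromatic bromination should go to C5, which is para to the chelated 2-OH, ortho to the 4-OH and less hindered than C3 between the two hydroxyls.

Step 2
Reactants: 2 1-(5-bromo-2,4-dihydroxyphenyl)ethanone; 3 allyltributylstannane
Product: 4 1-(5-allyl-2,4-dihydroxyphenyl)ethanone
Conditions: Pd(PPh3)4 (5 mol %), DMF, 95 °C, degassed
Reagents that add atoms: none
Why: Migita–Kosugi–Stille coupling of the aryl bromide with the allylstannane runs under neutral conditions that tolerate free phenols, and is stopped at full conversion to limit allyl-to-propenyl migration.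

Step 3
Reactants: 4 1-(5-allyl-2,4-dihydroxyphenyl)ethanone
Product: 5 1-[5-allyl-2-hydroxy-4-(triisopropylsilyloxy)phenyl]ethanone
Conditions: TIPSCl (1.1 equiv), imidazole, DMF, 0 °C → rt
Reagents that add atoms: chlorotriisopropylsilane, CC(C)[Si](Cl)(C(C)C)C(C)C
Why: Selective O-silylation, because the 2-OH is held in a hydrogen bond to the ketone and only the 4-OH should react.

Step 4
Reactants: 5 1-[5-allyl-2-hydroxy-4-(triisopropylsilyloxy)phenyl]ethanone
Product: 6 rac-1-[5-allyl-2-hydroxy-4-(triisopropylsilyloxy)phenyl]ethanol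
Conditions: NaBH4, THF/MeOH, 0 °C; pH 7 buffer work-up; used crude
Reagents that add atoms: none
Why: Borohydride reduction of the aryl ketone; the carbinol centre forms racemic and is erased in step 7, and the neutral work-up avoids ionisation of the electron-rich benzylic alcohol.

Step 5
Reactants: 6 rac-1-[5-allyl-2-hydroxy-4-(triisopropylsilyloxy)phenyl]ethanol
Product: 7 rac-4-allyl-2-[1-(p-tolylsulfonyl)ethyl]-5-(triisopropylsilyloxy)phenol
Conditions: p-TolSO2H (1.5 equiv), 4 Å MS, CH2Cl2, rt
Reagents that add atoms: p-toluenesulfinic acid, Cc1ccc(cc1)S(O)=O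
Why: SN1-type substitution: the sulfinic acid ionises the benzylic alcohol (cation stabilised by the ortho-OH and para-silyloxy groups) and sulfinate is taken up at sulfur to give the sulfone, the thermodynamic product.

Step 6
Reactants: 8 3,4,5-trimethoxybenzyl chloride; 9 (1R,4R,5R)-isothiocineole
Product: 10 (1R,4R,5R)-4,7,7-trimethyl-6-(3,4,5-trimethoxybenzyl)-6-thiabicyclo[3.2.1]octan-6-ium tetrafluoroborate
Conditions: NaBF4, NaI (cat.), acetone, rt
Reagents that add atoms: sodium tetrafluoroborate, [Na+].F[B-](F)(F)F
Why: SN2 S-alkylation of the sulfide with anion metathesis; the non-nucleophilic counter-ion keeps the electron-rich benzylic sulfonium salt from reverting to halide and sulfide.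

Step 7
Reactants: 7 rac-4-allyl-2-[1-(p-tolylsulfonyl)ethyl]-5-(triisopropylsilyloxy)phenol; 10 the isothiocineole-derived sulfonium tetrafluoroborate
Product: 14 (2S,3S)-5-allyl-3-methyl-6-(triisopropylsilyloxy)-2-(3,4,5-trimethoxyphenyl)-2,3-dihydrobenzofuran, via ortho-quinone methide 11 (not isolated), via benzylic sulfonium ylide 12 (not isolated), via anti betaine 13 (not isolated)
Conditions: 10 (1.5 equiv), Cs2CO3 (3 equiv), MeCN/CH2Cl2, 0 °C, slow addition of 7, then rt
Reagents that add atoms: none
Why: Proposed new method: carbonate deprotonates phenol 7, sulfinate leaves (E1cB) to give the (E)-quinone methide 11, and the same base turns 10 into ylide 12, whose carbon adds to the ethylidene carbon (future C3) with re-aromatisation to the phenoxide betaine 13, which closes by attack of O1 on C2 with loss of isothiocineole. The closest known reactions are the trans-selective [4+1] annulation of sulfonium ylides with quinone methides released from 2-(1-tosylalkyl)phenols and the isothiocineole-controlled benzylidene transfers to aldehydes and imines; combining them is the new element. The dihydrofuran ring is the only ring closed, by 5-exo-tet SN2 formation of O1–C2 after C2–C3 has been made in the conjugate addition. C2 is controlled by the sulfide scaffold, which fixes the ylide conformation and shields one face of the ylide carbon, and is inverted once in the ring closure; C3 is set relative to C2 in the addition, the anti betaine being favoured and leading to the trans ring. The step needs capture of 11 before it tautomerises to the vinylphenol and trans over cis closure: the E geometry of 11 (no 1,5-hydrogen shift), its reversible storage as sulfone 7 by sulfinate re-addition, the excess of 10 with slow addition of 7, and the lower strain of the trans closure should secure this.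

Step 8
Reactants: 14 (2S,3S)-5-allyl-3-methyl-6-(triisopropylsilyloxy)-2-(3,4,5-trimethoxyphenyl)-2,3-dihydrobenzofuran
Product: 15 (2S,3S)-5-allyl-3-methyl-2-(3,4,5-trimethoxyphenyl)-2,3-dihydrobenzofuran-6-ol
Conditions: TBAF, AcOH, THF, 0 °C
Reagents that add atoms: none
Why: Fluoride cleavage of the aryl silyl ether under acetic acid buffering; C2 and C3 carry no acidifying group and should not be touched.

Step 9
Reactants: 15 (2S,3S)-5-allyl-3-methyl-2-(3,4,5-trimethoxyphenyl)-2,3-dihydrobenzofuran-6-ol
Product: 16 (2S,3S,5R)-5-allyl-5-hydroxy-3-methyl-2-(3,4,5-trimethoxyphenyl)-2,3-dihydrobenzofuran-6(5H)-one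
Conditions: 4-isopropyl-2-(2-iodylphenyl)-4,5-dihydrooxazole (1.2 equiv, of the handedness that delivers 5R; from the iodoarene and dimethyldioxirane), CH2Cl2, −40 → 0 °C; then H2O; used at once
Reagents that add atoms: 4-isopropyl-2-(2-iodylphenyl)-4,5-dihydrooxazole, CC(C)C1COC(=N1)c1ccccc1I(=O)=O
Why: Ortho-hydroxylative phenol dearomatisation with a chiral λ5-iodane, in which O6 binds iodine(V) and oxygen is passed within the complex to the ortho carbon C5 (allyl-bearing and para to O1); the 5R centre is set by the reagent, since C2 and C3 are too remote to bias the face, and the 5S epimer is a diastereomer that chromatography should remove.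

Step 10
Reactants: 16 (2S,3S,5R)-5-allyl-5-hydroxy-3-methyl-2-(3,4,5-trimethoxyphenyl)-2,3-dihydrobenzofuran-6(5H)-one
Product: 17 (2S,3S,5R)-5-allyl-5-methoxy-3-methyl-2-(3,4,5-trimethoxyphenyl)-2,3-dihydrobenzofuran-6(5H)-one (target)
Conditions: MeI (excess), Ag2O, 4 Å MS, CH2Cl2, rt, dark; kept below 30 °C
Reagents that add atoms: iodomethane, CI
Why: Purdie-type silver oxide methylation etherifies the tertiary alcohol without a free alkoxide, which should avoid anionic oxy-Cope migration of the allyl group and ketol rearrangement; only the O–H bond reacts, so C5 keeps its configuration.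

## Compound list

1 | 2',4'-dihydroxyacetophenone | CC(=O)c1ccc(O)cc1O | starting material
2 | 1-(5-bromo-2,4-dihydroxyphenyl)ethanone | CC(=O)c1cc(Br)c(O)cc1O | intermediate
3 | allyltributylstannane | C=CC[Sn](CCCC)(CCCC)CCCC | starting material
4 | 1-(5-allyl-2,4-dihydroxyphenyl)ethanone | CC(=O)c1cc(CC=C)c(O)cc1O | intermediate
5 | 1-[5-allyl-2-hydroxy-4-(triisopropylsilyloxy)phenyl]ethanone | CC(=O)c1cc(CC=C)c(O[Si](C(C)C)(C(C)C)C(C)C)cc1O | intermediate
6 | rac-1-[5-allyl-2-hydroxy-4-(triisopropylsilyloxy)phenyl]ethanol | CC(O)c1cc(CC=C)c(O[Si](C(C)C)(C(C)C)C(C)C)cc1O | intermediate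
7 | rac-4-allyl-2-[1-(p-tolylsulfonyl)ethyl]-5-(triisopropylsilyloxy)phenol | CC(c1cc(CC=C)c(O[Si](C(C)C)(C(C)C)C(C)C)cc1O)S(=O)(=O)c1ccc(C)cc1 | intermediate
8 | 3,4,5-trimethoxybenzyl chloride | COc1cc(CCl)cc(OC)c1OC | starting material
9 | (1R,4R,5R)-isothiocineole (4,7,7-trimethyl-6-thiabicyclo[3.2.1]octane) | C[C@@H]1CC[C@@H]2C[C@H]1SC2(C)C | starting material
10 | (1R,4R,5R)-4,7,7-trimethyl-6-(3,4,5-trimethoxybenzyl)-6-thiabicyclo[3.2.1]octan-6-ium tetrafluoroborate | C[C@@H]1CC[C@@H]2C[C@H]1[S+](Cc1cc(OC)c(OC)c(OC)c1)C2(C)C.F[B-](F)(F)F | intermediate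
11 | (E)-4-allyl-6-ethylidene-3-(triisopropylsilyloxy)cyclohexa-2,4-dien-1-one | C/C=C1\C=C(CC=C)C(O[Si](C(C)C)(C(C)C)C(C)C)=CC1=O | intermediate
12 | isothiocineole-derived (3,4,5-trimethoxyphenyl)methylide | C[C@@H]1CC[C@@H]2C[C@H]1[S+]([CH-]c1cc(OC)c(OC)c(OC)c1)C2(C)C | intermediate
13 | anti betaine: 2-[1-methyl-2-(isothiocineolium-6-yl)-2-(3,4,5-trimethoxyphenyl)ethyl]phenoxide leading to (2S,3S) | C[C@@H]1CC[C@@H]2C[C@H]1[S+]([C@@H](c1cc(OC)c(OC)c(OC)c1)[C@@H](C)c1cc(CC=C)c(O[Si](C(C)C)(C(C)C)C(C)C)cc1[O-])C2(C)C | intermediate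
14 | (2S,3S)-5-allyl-3-methyl-6-(triisopropylsilyloxy)-2-(3,4,5-trimethoxyphenyl)-2,3-dihydrobenzofuran | C=CCc1cc2c(cc1O[Si](C(C)C)(C(C)C)C(C)C)O[C@H](c1cc(OC)c(OC)c(OC)c1)[C@H]2C | intermediate
15 | (2S,3S)-5-allyl-3-methyl-2-(3,4,5-trimethoxyphenyl)-2,3-dihydrobenzofuran-6-ol | C=CCc1cc2c(cc1O)O[C@H](c1cc(OC)c(OC)c(OC)c1)[C@H]2C | intermediate
16 | (2S,3S,5R)-5-allyl-5-hydroxy-3-methyl-2-(3,4,5-trimethoxyphenyl)-2,3-dihydrobenzofuran-6(5H)-one | C=CC[C@@]1(O)C=C2C(=CC1=O)O[C@H](c1cc(OC)c(OC)c(OC)c1)[C@H]2C | intermediate
17 | (2S,3S,5R)-5-allyl-5-methoxy-3-methyl-2-(3,4,5-trimethoxyphenyl)-2,3-dihydrobenzofuran-6(5H)-one | C=CC[C@@]1(OC)C=C2C(=CC1=O)O[C@H](c1cc(OC)c(OC)c(OC)c1)[C@H]2C | target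

## Step count and risks

Total steps: 10. Longest linear sequence: 9 (steps 1–5 and 7–10 from compound 1); step 6 is a one-step branch.

Steps most likely to fail:

1. Step 7 (Proposed new method). The quinone methide may tautomerise to the vinylphenol before the ylide reaches it. The sulfonium salt may transfer its benzyl group to phenoxide or sulfinate. The sulfide may discriminate the ylide faces less well against a C=C acceptor than it does against C=O or C=N, and the cis ring may form alongside the trans.
   Fallback (known chemistry), setting out from 7 and 8 and returning at 15: chloride 8 is alkylated onto dimethyl sulfide (Me2S, NaBF4, acetone) to give dimethyl(3,4,5-trimethoxybenzyl)sulfonium tetrafluoroborate F1. F1, 7 and Cs2CO3 in MeCN should give, through dimethylsulfonium (3,4,5-trimethoxyphenyl)methylide F2 and quinone methide 11, the trans-dihydrobenzofuran as the racemate, that is 14 together with its (2R,3R) enantiomer F3. Desilylation as in step 8 then gives 15 together with the (2R,3R) phenol F4, and preparative HPLC on a chiral stationary phase delivers 15, where the route is rejoined.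

2. Step 9. Oxygen may be delivered to the unsubstituted ortho carbon C7 instead of C5, which leads on to an ortho-quinone. Facial selectivity at C5 may be low. Quinol 16 may undergo [4+2] cyclodimerisation before it is methylated.
   Fallback, setting out from 15 and returning at 16: Wessely acetoxylation (Pb(OAc)4, AcOH/CH2Cl2, 0 °C), in which acetate is passed from an aryloxy-lead(IV) species to the ortho carbon. It should give (2S,3S,5R)-5-acetoxy-5-allyl-3-methyl-2-(3,4,5-trimethoxyphenyl)-2,3-dihydrobenzofuran-6(5H)-one F5 and its 5S epimer F6 without reagent control. The two are diastereomers and are separated by chromatography. Methanolysis of F5 (K2CO3 cat., MeOH, 0 °C) gives 16.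

3. Step 10. Etherification of the hindered tertiary ketol may be slow, leaving time for [3,3] migration of the allyl group from C5 to C3a, ketol rearrangement or dimerisation.
   Fallback, setting out from 15 and returning at 17 without passing through 16: methoxylative dearomatisation with PhI(OAc)2 in MeOH at −40 °C, in which methanol captures the oxidised phenol at C5 (para to O1). It should give 17 together with the 5S epimer, (2S,3S,5S)-5-allyl-5-methoxy-3-methyl-2-(3,4,5-trimethoxyphenyl)-2,3-dihydrobenzofuran-6(5H)-one F7, from which 17 is separated by chromatography. Capture at C3a is the expected competing pathway and lowers the return.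

## Further compounds

F1 | step 7 | dimethyl(3,4,5-trimethoxybenzyl)sulfonium tetrafluoroborate | COc1cc(C[S+](C)C)cc(OC)c1OC.F[B-](F)(F)F
F2 | step 7 | dimethylsulfonium (3,4,5-trimethoxyphenyl)methylide | C[S+](C)[CH-]c1cc(OC)c(OC)c(OC)c1
F3 | step 7 | (2R,3R)-5-allyl-3-methyl-6-(triisopropylsilyloxy)-2-(3,4,5-trimethoxyphenyl)-2,3-dihydrobenzofuran | C=CCc1cc2c(cc1O[Si](C(C)C)(C(C)C)C(C)C)O[C@@H](c1cc(OC)c(OC)c(OC)c1)[C@@H]2C
F4 | step 7 | (2R,3R)-5-allyl-3-methyl-2-(3,4,5-trimethoxyphenyl)-2,3-dihydrobenzofuran-6-ol | C=CCc1cc2c(cc1O)O[C@@H](c1cc(OC)c(OC)c(OC)c1)[C@@H]2C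
F5 | step 9 | (2S,3S,5R)-5-acetoxy-5-allyl-3-methyl-2-(3,4,5-trimethoxyphenyl)-2,3-dihydrobenzofuran-6(5H)-one | C=CC[C@@]1(OC(C)=O)C=C2C(=CC1=O)O[C@H](c1cc(OC)c(OC)c(OC)c1)[C@H]2C
F6 | step 9 | (2S,3S,5S)-5-acetoxy-5-allyl-3-methyl-2-(3,4,5-trimethoxyphenyl)-2,3-dihydrobenzofuran-6(5H)-one | C=CC[C@]1(OC(C)=O)C=C2C(=CC1=O)O[C@H](c1cc(OC)c(OC)c(OC)c1)[C@H]2C
F7 | step 10 | (2S,3S,5S)-5-allyl-5-methoxy-3-methyl-2-(3,4,5-trimethoxyphenyl)-2,3-dihydrobenzofuran-6(5H)-one | C=CC[C@]1(OC)C=C2C(=CC1=O)O[C@H](c1cc(OC)c(OC)c(OC)c1)[C@H]2C
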